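**Retrosynthetic overview**

1. Feature used: the two tertiary C–OH groups sit on the ring-fusion carbons C1 and C5 of the C2-symmetric 3,7-dioxabicyclo[3.3.0]octane (ring A: C1–C2–O3–C4–C5; ring B: C5–C6–O7–C8–C1). Each is flanked by a ring CH2 (C8, C4); with C4 and C8 drawn as lactone C=O, H-1 and H-5 become enolisable.
2. 18 ⇐ 17 (O–Si cleavage) ⇐ 16 ⇐ 15: C4 and C8 are taken back from CH2 through CH(OH) to C=O.
3. 15 ⇐ 11: the C1–O and C5–O bonds are disconnected to the C–H bonds of the cis-fused dilactone (two lactone-enolate hydroxylations in one flask).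
4. 11 ⇐ 9: ring A (O3–C4) and then ring B (O7–C8) are opened to a C2-symmetric bis-aldol carrying two oxazolidinone auxiliaries. In the forward sense both rings close in step 4, ring A first, and no ring is formed afterwards.
5. 9 ⇐ 6 + two molecules of 2: C1–C2 and C5–C6 by a two-fold Evans syn-aldol of the succinyl bis-imide; 6 ⇐ 3 + 4; 2 ⇐ 1.

Key step: step 5

Remark: locants follow the 3,7-dioxabicyclo[3.3.0]octane skeleton throughout; Ar = 4-(tert-butyldimethylsilyloxy)-3-methoxyphenyl; bis-lactol 16 is carried on as its mixture of anomers because step 7 removes both anomeric centres.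

**Route**

Step 1
Reactants: 1 vanillin
Product: 2 4-(tert-butyldimethylsilyloxy)-3-methoxybenzaldehyde
Conditions: TBSCl, imidazole, DMF, rt
Reagents that add atoms: tert-butyldimethylsilyl chloride, CC(C)(C)[Si](C)(C)Cl
Why: Imidazole-promoted O-silylation of the phenol is chemoselective, leaves the aldehyde untouched, and the aryl silyl ether should tolerate every later step up to the fluoride cleavage.

Step 2
Reactants: 3 (R)-4-benzyl-1,3-oxazolidin-2-one (2 equiv); 4 succinyl chloride
Product: 6 1,4-bis[(4R)-4-benzyl-2-oxo-1,3-oxazolidin-3-yl]butane-1,4-dione, via lithium oxazolidinide 5 (not isolated)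
Conditions: n-BuLi, THF, −78 °C; then 4 (0.5 equiv), −78 → 0 °C
Reagents that add atoms: none
Why: N-Acylation of the lithiated oxazolidinone by both acid chloride groups of 4 gives the bis-imide (imide formation), and the auxiliary stereocentre is not involved.

Step 3
Reactants: 6 bis-imide; 2 aldehyde (2.5 equiv)
Product: 9 (2R,3R)-1,4-bis[(4R)-4-benzyl-2-oxo-1,3-oxazolidin-3-yl]-2,3-bis[(R)-hydroxy(Ar)methyl]butane-1,4-dione, via bis(dibutylboron) dienolate 7 (not isolated), via bis(dibutylboron) aldolate 8 (not isolated)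
Conditions: Bu2BOTf (2.4 equiv), i-Pr2NEt (2.8 equiv), CH2Cl2, −78 → 0 °C; 2, −78 → 0 °C; MeOH, aq. KH2PO4/K2HPO4 (pH 7), 30% H2O2, 0 °C
Reagents that add atoms: none
Why: This is an Evans syn-aldol run at both termini: soft enolisation gives the (Z,Z)-bis(boron enolate), and each enolate adds to 2 through a closed chair transition state on the face away from the benzyl group of its own (R)-oxazolidinone, so both halves should receive the same syn (α-R, carbinol-R) configuration and the adduct is C2-symmetric.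

Step 4
Reactants: 9 bis-aldol
Product: 11 (1R,2R,5R,6R)-2,6-bis(Ar)-3,7-dioxabicyclo[3.3.0]octane-4,8-dione, via monolactone imide 10 (not isolated)
Conditions: 4-(dimethylamino)pyridine (0.2 equiv), CH2Cl2, rt → 40 °C
Reagents that add atoms: none
Why: Each hydroxyl is γ to the imide carbonyl of the other half, so two intramolecular acyl transfers (lactonisation, 5-exo-trig) should close ring A and then ring B with release of auxiliary 3; the (2R,3R) backbone already holds the second arm cis to the remaining acyl group and the syn-aldol relationship puts each aryl group exo, so no stereocentre is touched.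

Step 5
Reactants: 11 dilactone
Product: 15 (1R,2S,5R,6S)-1,5-dihydroxy-2,6-bis(Ar)-3,7-dioxabicyclo[3.3.0]octane-4,8-dione, via potassium enolate 12 (not isolated), via monohydroxy alkoxide 13 (not isolated), via enolate alkoxide 14 (not isolated)
Conditions: KN(SiMe3)2 (1.1 equiv), THF, −78 °C; 2-(phenylsulfonyl)-3-phenyloxaziridine (1.3 equiv), −78 °C; KN(SiMe3)2 (1.4 equiv), −78 °C; the oxaziridine (1.5 equiv), −78 °C; AcOH, −78 °C
Reagents that add atoms: 2-(phenylsulfonyl)-3-phenyloxaziridine, O=S(=O)(c1ccccc1)N1OC1c1ccccc1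
Why: KN(SiMe3)2 removes H-1 (α to the C8 carbonyl) and the enolate carbon attacks the oxaziridine oxygen with loss of the N-sulfonyl imine to give the C1 alkoxide, after which deprotonation at C5 (α to C4=O) and a second oxygen transfer complete the diol. The closest known reaction type is the α-hydroxylation of ester and lactone enolates with N-sulfonyloxaziridines. No ring is closed or opened; two C–O bonds are formed. Both new stereocentres (C1, C5) are fixed by the ring fusion: a bicyclo[3.3.0] dilactone can only be cis-fused, so oxygen must arrive on the convex face that carried the hydrogen, which means retention and a cis relation to the exo aryl group on the neighbouring carbon. The step needs oxygen transfer to outrun β-acyloxy elimination (opening at C2–O3 or C6–O7) and retro-aldol cleavage of the C1–C5 bond from the alkoxide; the fused five-membered rings hold these bonds close to the nodal plane of the enolate or carbonyl π system, and short enolate lifetimes at −78 °C with potassium as counter-ion should do the rest.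

Step 6
Reactants: 15 dihydroxy dilactone
Product: 16 (1R,2S,5R,6S)-2,6-bis(Ar)-3,7-dioxabicyclo[3.3.0]octane-1,4,5,8-tetrol (bis-lactol, anomers at C4 and C8)
Conditions: i-Bu2AlH (6 equiv), CH2Cl2, −78 °C; aq. KNaC4H4O6 (potassium sodium tartrate)
Reagents that add atoms: none
Why: Partial reduction of lactones to lactols: two equivalents are consumed by the tertiary hydroxyls, the tetrahedral adduct at each carbonyl is stable at −78 °C until the tartrate work-up, the aryl silyl ethers and benzylic ethers are inert, and the anomeric centres need no control.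

Step 7
Reactants: 16 bis-lactol
Product: 17 (1R,2S,5R,6S)-2,6-bis(Ar)-3,7-dioxabicyclo[3.3.0]octane-1,5-diol
Conditions: Et3SiH (8 equiv), BF3·OEt2 (3 equiv), CH2Cl2, −78 → −40 °C; aq. NaHCO3
Reagents that add atoms: none
Why: Ionic hydrogenation of lactols: BF3 ionises each hemiacetal C–OH bond and Et3SiH delivers hydride to C4 and C8, and at low temperature the hemiacetal carbons should ionise much faster than the benzylic C2–O3 and C6–O7 ether bonds, so the four stereocentres stay as set.

Step 8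
Reactants: 17 bis-silyl ether
Product: 18 (1R,2S,5R,6S)-2,6-bis(4-hydroxy-3-methoxyphenyl)-3,7-dioxabicyclo[3.3.0]octane-1,5-diol (target)
Conditions: Bu4NF, AcOH, THF, 0 °C
Reagents that add atoms: none
Why: Fluoride-induced cleavage of the two aryl O–Si bonds (desilylation), buffered with AcOH so that the freed phenol is not left as a phenoxide able to open the p-hydroxybenzylic ether through a quinone methide; no stereocentre is touched.

**Compound list**

1 | vanillin | COc1cc(C=O)ccc1O | starting material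
2 | 4-(tert-butyldimethylsilyloxy)-3-methoxybenzaldehyde | COc1cc(C=O)ccc1O[Si](C)(C)C(C)(C)C | intermediate
3 | (R)-4-benzyl-1,3-oxazolidin-2-one | O=C1N[C@H](Cc2ccccc2)CO1 | starting material
4 | succinyl chloride | O=C(Cl)CCC(Cl)=O | starting material
5 | lithium (R)-4-benzyl-2-oxo-1,3-oxazolidin-3-ide | [Li+].O=C1[N-][C@H](Cc2ccccc2)CO1 | intermediate
6 | 1,4-bis[(4R)-4-benzyl-2-oxo-1,3-oxazolidin-3-yl]butane-1,4-dione | O=C(CCC(=O)N1[C@H](Cc2ccccc2)COC1=O)N1[C@H](Cc2ccccc2)COC1=O | intermediate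
7 | 3,3'-[(1Z,3Z)-1,4-bis(dibutylboryloxy)buta-1,3-diene-1,4-diyl]bis[(4R)-4-benzyl-1,3-oxazolidin-2-one] | CCCCB(CCCC)O/C(=C\C=C(/OB(CCCC)CCCC)N1[C@H](Cc2ccccc2)COC1=O)N1[C@H](Cc2ccccc2)COC1=O | intermediate
8 | bis(O-dibutylboryl) aldolate of 9 | O=C([C@@H]([C@@H](OB(CCCC)CCCC)c1ccc(O[Si](C)(C)C(C)(C)C)c(OC)c1)[C@H]([C@@H](OB(CCCC)CCCC)c1ccc(O[Si](C)(C)C(C)(C)C)c(OC)c1)C(=O)N1[C@H](Cc2ccccc2)COC1=O)N1[C@H](Cc2ccccc2)COC1=O | intermediate
9 | (2R,3R)-1,4-bis[(4R)-4-benzyl-2-oxo-1,3-oxazolidin-3-yl]-2,3-bis[(R)-hydroxy(Ar)methyl]butane-1,4-dione | O=C([C@@H]([C@@H](O)c1ccc(O[Si](C)(C)C(C)(C)C)c(OC)c1)[C@H]([C@@H](O)c1ccc(O[Si](C)(C)C(C)(C)C)c(OC)c1)C(=O)N1[C@H](Cc2ccccc2)COC1=O)N1[C@H](Cc2ccccc2)COC1=O | intermediate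
10 | (4R)-4-benzyl-3-{(2R,3R,4R)-2-Ar-4-[(R)-Ar(hydroxy)methyl]-5-oxooxolane-3-carbonyl}-1,3-oxazolidin-2-one | O=C1O[C@@H](c2ccc(O[Si](C)(C)C(C)(C)C)c(OC)c2)[C@H](C(=O)N2[C@H](Cc3ccccc3)COC2=O)[C@@H]1[C@@H](O)c1ccc(O[Si](C)(C)C(C)(C)C)c(OC)c1 | intermediate
11 | (1R,2R,5R,6R)-2,6-bis(Ar)-3,7-dioxabicyclo[3.3.0]octane-4,8-dione | COc1cc([C@@H]2OC(=O)[C@H]3[C@H](c4ccc(O[Si](C)(C)C(C)(C)C)c(OC)c4)OC(=O)[C@@H]23)ccc1O[Si](C)(C)C(C)(C)C | intermediate
12 | potassium C1(C8)-enolate of 11 | COc1cc([C@@H]2OC(=O)[C@H]3[C@H](c4ccc(O[Si](C)(C)C(C)(C)C)c(OC)c4)OC([O-])=C23)ccc1O[Si](C)(C)C(C)(C)C.[K+] | intermediate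
13 | potassium C1-alkoxide of the 1-hydroxy dilactone (O in place of H-1, same face) | COc1cc([C@@H]2OC(=O)[C@H]3[C@H](c4ccc(O[Si](C)(C)C(C)(C)C)c(OC)c4)OC(=O)[C@@]23[O-])ccc1O[Si](C)(C)C(C)(C)C.[K+] | intermediate
14 | dipotassium C5(C4)-enolate C1-alkoxide | COc1cc([C@@H]2OC([O-])=C3[C@H](c4ccc(O[Si](C)(C)C(C)(C)C)c(OC)c4)OC(=O)[C@@]23[O-])ccc1O[Si](C)(C)C(C)(C)C.[K+].[K+] | intermediate
15 | (1R,2S,5R,6S)-1,5-dihydroxy-2,6-bis(Ar)-3,7-dioxabicyclo[3.3.0]octane-4,8-dione | COc1cc([C@@H]2OC(=O)[C@@]3(O)[C@H](c4ccc(O[Si](C)(C)C(C)(C)C)c(OC)c4)OC(=O)[C@@]23O)ccc1O[Si](C)(C)C(C)(C)C | intermediate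
16 | (1R,2S,5R,6S)-2,6-bis(Ar)-3,7-dioxabicyclo[3.3.0]octane-1,4,5,8-tetrol | COc1cc([C@@H]2OC(O)[C@@]3(O)[C@H](c4ccc(O[Si](C)(C)C(C)(C)C)c(OC)c4)OC(O)[C@@]23O)ccc1O[Si](C)(C)C(C)(C)C | intermediate
17 | (1R,2S,5R,6S)-2,6-bis(Ar)-3,7-dioxabicyclo[3.3.0]octane-1,5-diol | COc1cc([C@@H]2OC[C@@]3(O)[C@H](c4ccc(O[Si](C)(C)C(C)(C)C)c(OC)c4)OC[C@@]23O)ccc1O[Si](C)(C)C(C)(C)C | intermediate
18 | (1R,2S,5R,6S)-2,6-bis(4-hydroxy-3-methoxyphenyl)-3,7-dioxabicyclo[3.3.0]octane-1,5-diol | COc1cc([C@@H]2OC[C@@]3(O)[C@H](c4ccc(O)c(OC)c4)OC[C@@]23O)ccc1O | target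

Total step count: 8. Longest linear sequence: 7 steps (steps 2–8, or step 1 followed by steps 3–8).

**Steps most likely to fail**

Step 5. A lactone ring may open by β-acyloxy elimination from the enolate. The second deprotonation next to the potassium alkoxide may stay incomplete. Base or enolate may be consumed by addition to the N-sulfonyl imine formed in the first oxygen transfer. Oxygen transfer may be slow past the exo aryl group. The fallback replaces the anionic oxygen transfer by a Rubottom oxidation of neutral silyl ketene acetals and sets out from 11. LiN(SiMe3)2 is added to 11 and Me3SiCl in THF at −78 °C (trapping in situ) to give mono(silyl ketene acetal) F1. Dimethyldioxirane in acetone at −78 °C should epoxidise its convex face, and citric acid work-up should give monohydroxy dilactone F2. The same two operations on F2 with two equivalents of base and Me3SiCl should give the O-silylated silyl ketene acetal F3, and dimethyldioxirane followed by citric acid in MeOH should give 15, where the route is rejoined.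

Step 3. The second enolisation or the second aldol at the crowded dienolate may stall. Facial control may erode if the auxiliary and the newly formed neighbouring stereocentre disagree. Lactonisation may set in early and remove the directing imide before the second aldol. The fallback builds the dilactone by phenol oxidation and resolves it, setting out from 1. Knoevenagel–Doebner condensation of 1 with malonic acid (pyridine, piperidine, 90 °C) gives ferulic acid F4. Oxidative β–β coupling with FeCl3 and O2 in aqueous acetone, in which both carboxyl groups trap the bis-quinone methide, should give the racemic exo,exo dilactone diphenol F5. TBSCl and imidazole in DMF give the racemic bis-silyl ether F6. Preparative chromatography on a chiral stationary phase delivers the (1R,2R,5R,6R) enantiomer, which is 11, where the route is rejoined.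

Step 7. BF3 may ionise the electron-rich benzylic C2–O3 and C6–O7 bonds, leading to epimerisation at C2 and C6 or reductive ring opening. This competes with ionisation of the lactols, which is slowed by the hydroxyl on the adjacent carbon. The fallback avoids cationic conditions and sets out from 15. LiBH4 in THF (0 °C → rt) reduces both lactones to hexaol F7. TsCl (2.2 equiv) in pyridine (0 → 40 °C) should sulfonylate only the two primary hydroxyls to give bis-tosylate F8. Each benzylic hydroxyl then displaces the tosylate of the other half (Williamson-type 5-exo-tet closure at CH2, so every stereocentre is retained) to give 17, where the route is rejoined.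

**Further compounds**

F1 | step 5 | mono(trimethylsilyl ketene acetal) of 11 at C1/C8 | COc1cc([C@@H]2OC(=O)[C@H]3[C@H](c4ccc(O[Si](C)(C)C(C)(C)C)c(OC)c4)OC(O[Si](C)(C)C)=C23)ccc1O[Si](C)(C)C(C)(C)C
F2 | step 5 | 1-hydroxy-2,6-bis(Ar)-3,7-dioxabicyclo[3.3.0]octane-4,8-dione (OH in place of H-1, same face) | COc1cc([C@@H]2OC(=O)[C@H]3[C@H](c4ccc(O[Si](C)(C)C(C)(C)C)c(OC)c4)OC(=O)[C@@]23O)ccc1O[Si](C)(C)C(C)(C)C
F3 | step 5 | 1-O-trimethylsilyl C5/C4 trimethylsilyl ketene acetal of F2 | COc1cc([C@@H]2OC(O[Si](C)(C)C)=C3[C@H](c4ccc(O[Si](C)(C)C(C)(C)C)c(OC)c4)OC(=O)[C@@]23O[Si](C)(C)C)ccc1O[Si](C)(C)C(C)(C)C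
F4 | step 3 | ferulic acid | COc1cc(/C=C/C(=O)O)ccc1O
F5 | step 3 | racemic (1R*,2R*,5R*,6R*)-2,6-bis(4-hydroxy-3-methoxyphenyl)-3,7-dioxabicyclo[3.3.0]octane-4,8-dione | COc1cc([C@@H]2OC(=O)[C@H]3[C@H](c4ccc(O)c(OC)c4)OC(=O)[C@@H]23)ccc1O.COc1cc([C@H]2OC(=O)[C@@H]3[C@@H](c4ccc(O)c(OC)c4)OC(=O)[C@H]23)ccc1O
F6 | step 3 | racemic 11 | COc1cc([C@@H]2OC(=O)[C@H]3[C@H](c4ccc(O[Si](C)(C)C(C)(C)C)c(OC)c4)OC(=O)[C@@H]23)ccc1O[Si](C)(C)C(C)(C)C.COc1cc([C@H]2OC(=O)[C@@H]3[C@@H](c4ccc(O[Si](C)(C)C(C)(C)C)c(OC)c4)OC(=O)[C@H]23)ccc1O[Si](C)(C)C(C)(C)C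
F7 | step 7 | (1S,2R,3R,4S)-1,4-bis(Ar)-2,3-bis(hydroxymethyl)butane-1,2,3,4-tetrol | COc1cc([C@H](O)[C@](O)(CO)[C@@](O)(CO)[C@@H](O)c2ccc(O[Si](C)(C)C(C)(C)C)c(OC)c2)ccc1O[Si](C)(C)C(C)(C)C
F8 | step 7 | bis(primary p-toluenesulfonate) of F7 | COc1cc([C@H](O)[C@](O)(COS(=O)(=O)c2ccc(C)cc2)[C@@](O)(COS(=O)(=O)c2ccc(C)cc2)[C@@H](O)c2ccc(O[Si](C)(C)C(C)(C)C)c(OC)c2)ccc1O[Si](C)(C)C(C)(C)C
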